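**Plan**

- Cuts (labdane numbering, α = face opposite the C10 methyl): C11–C12 between a ring-B diene and a C5 lactone aldehyde; the imide C15–N bond (succinimide from a paraconic amide by O→N acyl transfer); C2–Cl (C–H chlorination); C6–O (allylic oxidation).
- Enabling feature: the 4-penten-1-ol array C12(OH)–C11H2–C9(H)–C8(=C17H2) on ring B is the retron of a nickel-catalysed diene/aldehyde homoallylation, so the precursor is the s-cis-locked bis-exocyclic diene C11=C9–C8=C17 on ring B.
- Forward order: the trans-decalin is bought as (+)-sclareolide and chlorinated at C2. Its lactone carbon C12 is excised, C6 is oxidised, and acetate loss plus deconjugation give the 6β-hydroxy diene (the C9 centre is erased on purpose).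
- The diene and the aldehyde are then joined at C11–C12; the γ-lactone is re-formed on the C12 oxygen, C16 is oxidised, and the succinimide ring is closed last.
- Stereochemistry: C5 and C10 come from sclareolide; C2 from α-face chlorine transfer; C6 from α-face hydride delivery; C9 and C12 together in the key step, relayed from the decalin; C13 from an organocatalytic hydroxymethylation.

Key step: step 9

Remark: labdane numbering is used for all decalin compounds (C17 on C8, C20 on C10, side chain C11–C16). The N-chloroamide of step 1 is assumed to be made in one operation from the commercial parent amide; this reagent preparation is not counted.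

**Step 1**
Reactants: 1 (+)-sclareolide
Product: 2 2α-chlorosclareolide
Conditions: N-chloro-N-tert-butyl-3,5-bis(trifluoromethyl)benzamide, Cs2CO3, PhH, 55 °C, visible light
Reagents that add atoms: N-chloro-N-tert-butyl-3,5-bis(trifluoromethyl)benzamide, CC(C)(C)N(Cl)C(=O)c1cc(cc(c1)C(F)(F)F)C(F)(F)F
Why: Amidyl-radical aliphatic C–H chlorination (N-chloroamide method, precedented on sclareolide): the bulky electrophilic amidyl radical should abstract the most accessible, electron-rich C2 hydrogen, and chlorine is delivered to the C2 radical from the α-face, anti to the axial C19 and C20 methyls, giving the equatorial 2α-chloride.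

**Step 2**
Reactants: 2 2α-chlorosclareolide
Product: 3 2α-chloro-8α-hydroxy-14,15,16-trinorlabdan-12-one (methyl ketone)
Conditions: MeLi, THF, −78 °C; then H2O
Reagents that add atoms: methyllithium, [Li]C
Why: Addition of MeLi to a lactone should stop at the ketone level because the tetrahedral lithium hemiketal alkoxide is stable at −78 °C (lactone to methyl ketone, known for sclareolide).

**Step 3**
Reactants: 3 2α-chloro-8α-hydroxy-14,15,16-trinorlabdan-12-one
Product: 4 2α-chloro-8α-hydroxy-12,13,14,15,16-pentanorlabdan-11-yl acetate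
Conditions: mCPBA, NaHCO3, CH2Cl2, 40 °C
Reagents that add atoms: 3-chloroperbenzoic acid, OOC(=O)c1cccc(Cl)c1
Why: Baeyer–Villiger oxidation, in which the primary alkyl group (C11) migrates in preference to methyl, so the old C12 leaves the skeleton as an acetyl group.

**Step 4**
Reactants: 4 2α-chloro-8α-hydroxy-12,13,14,15,16-pentanorlabdan-11-yl acetate
Product: 5 2α-chloro-12,13,14,15,16-pentanorlabd-7-en-11-yl acetate (2α-chlorodrimenyl acetate, 9α-H)
Conditions: TsOH·H2O (cat.), PhMe, 60 °C
Reagents that add atoms: none
Why: Acid-catalysed E1 dehydration of the tertiary alcohol under mildly equilibrating conditions should favour the endocyclic trisubstituted Δ7 alkene over the kinetic exocyclic isomer; the tetrasubstituted Δ8(9) isomer is the expected by-product.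

**Step 5**
Reactants: 5 2α-chlorodrimenyl acetate
Product: 6 2α-chloro-6-oxo-12,13,14,15,16-pentanorlabd-7-en-11-yl acetate
Conditions: Rh2(cap)4 (1 mol %), t-BuOOH, K2CO3, CH2Cl2, rt
Reagents that add atoms: tert-butyl hydroperoxide, CC(C)(C)OO
Why: Dirhodium caprolactamate/TBHP allylic oxidation should convert the only allylic ring methylene (C6) into the ketone, giving the conjugated 7-en-6-one.

**Step 6**
Reactants: 6 2α-chloro-6-oxo-12,13,14,15,16-pentanorlabd-7-en-11-yl acetate
Product: 7 2α-chloro-12,13,14,15,16-pentanorlabda-7,9(11)-dien-6-one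
Conditions: DBU, CH2Cl2, rt
Reagents that add atoms: none
Why: Vinylogous E1cB elimination: γ-deprotonation at C9 gives a dienolate that expels the C11 acetate and unveils the C9=C11 methylene.

**Step 7**
Reactants: 7 2α-chloro-12,13,14,15,16-pentanorlabda-7,9(11)-dien-6-one
Product: 10 2α-chloro-12,13,14,15,16-pentanorlabda-8(17),9(11)-dien-6β-ol, via potassium trienolate 8 (not isolated), via deconjugated ketone 9 (not isolated)
Conditions: KHMDS, THF, −78 °C; AcOH, −78 °C; then NaBH4, MeOH, −78 → 0 °C
Reagents that add atoms: none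
Why: Deconjugative isomerisation then reduction: the C17 methyl is the only γ-position left, so deprotonation gives the cross-conjugated trienolate, kinetic α-protonation at C7 gives the β,γ-unsaturated ketone, and borohydride attacks C6 from the α-face (the β-face is blocked by the axial C19 and C20 methyls) to set the axial 6β-alcohol.

**Step 8**
Reactants: 11 methyl 4-oxobutanoate
Product: 13 (3S)-5-oxooxolane-3-carbaldehyde, via hydroxy aldehyde 12 (not isolated)
Conditions: aq. CH2O, (R)-α,α-diphenylprolinol TMS ether (10 mol %), pH 7 buffer, PhMe, rt; then PPTS (cat.), CH2Cl2, rt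
Reagents that add atoms: formaldehyde, C=O
Why: Enamine-catalysed α-hydroxymethylation of an aldehyde: formaldehyde attacks the (E)-enamine on the face away from the diphenyl(silyloxy)methyl group to set C13 as S, and mild acid then closes the γ-lactone (5-exo-trig) with loss of methanol.

**Step 9**
Reactants: 10 2α-chloro-12,13,14,15,16-pentanorlabda-8(17),9(11)-dien-6β-ol; 13 (3S)-5-oxooxolane-3-carbaldehyde (used in excess)
Product: 16 (12S,13S)-2α-chloro-6β,16-dihydroxylabd-8(17)-en-15,12-olide (trans γ-lactone on the C12 oxygen), via borinate ester 14 (not isolated), via hydroxy lactone 15 (not isolated)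
Conditions: Ni(acac)2 (10 mol %), Et3B, THF, rt; aq. NH4Cl; then CSA (cat.), CH2Cl2, rt
Reagents that add atoms: none
Why: Ni(0), formed from Ni(acac)2 and Et3B, binds the s-cis-locked C11=C9–C8=C17 diene of 10 on the α-face (the β-face carries the axial C10 methyl) and couples C11 with the Et3B-activated aldehyde carbon of 13 by oxidative cyclisation to an oxanickelacycle (Ni on C9, η3 over C9–C8–C17); ethyl transfer from boron, β-hydride elimination (ethylene) and C–H reductive elimination at C9 then release the C8=C17 methylene and the borinate 14. The closest known reaction is the nickel-catalysed, triethylborane-promoted homoallylation of aldehydes with 1,3-dienes, which is known for 2,3-disubstituted dienes and for α-branched aliphatic aldehydes. No ring is closed in the C–C bond-forming event (the five-membered oxanickelacycle is transient); the acid work-up then closes the trans-4,5-disubstituted γ-lactone of 16 by 5-exo-trig acyl transfer from the primary C16 oxygen to the secondary C12 oxygen. C9 is set by hydrogen delivery from nickel on the α-face (9α-H, side chain β-equatorial); C12 is set in the oxanickelacycle (the 1,3-anti rule of this reaction, here 9S,12S); C13 is carried in unchanged from 13. The step needs bond formation at C11 and not at C17: this is expected because the bond forms at the diene terminus next to the more electron-rich internal carbon (C1 of isoprene), and C9 carries the fully alkylated C10 while C8 carries the CH2–CH(OH) arm, but it runs against sterics and is the main risk; the neutral conditions should keep the β-acyloxy aldehyde from epimerising or eliminating.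

**Step 10**
Reactants: 16 (12S,13S)-2α-chloro-6β,16-dihydroxylabd-8(17)-en-15,12-olide
Product: 17 (12S,13R)-2α-chloro-6β-hydroxy-15-oxo-12,15-epoxylabd-8(17)-en-16-oic acid (trans paraconic acid)
Conditions: TEMPO (20 mol %), PhI(OAc)2, MeCN/H2O, rt
Reagents that add atoms: water, O
Why: Oxoammonium (TEMPO/PhI(OAc)2) oxidation in aqueous acetonitrile takes the primary C16 alcohol to the acid via the aldehyde hydrate and should leave the hindered axial secondary 6β-alcohol untouched; any residual 15 is funnelled through 16 because only 16 has a primary alcohol.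

**Step 11**
Reactants: 17 (12S,13R)-2α-chloro-6β-hydroxy-15-oxo-12,15-epoxylabd-8(17)-en-16-oic acid
Product: 18 (12S,13R)-2α-chloro-6β-hydroxy-15-oxo-12,15-epoxylabd-8(17)-en-16-amide
Conditions: EDC·HCl, HOBt, NH4Cl, i-Pr2NEt, DMF, 0 °C → rt
Reagents that add atoms: ammonium chloride, [NH4+].[Cl-]
Why: Carbodiimide/HOBt amidation with ammonia released in situ, under conditions mild enough not to epimerise C13 or open the lactone.

**Step 12**
Reactants: 18 (12S,13R)-2α-chloro-6β-hydroxy-15-oxo-12,15-epoxylabd-8(17)-en-16-amide
Product: 19 haterumaimide F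
Conditions: t-BuOK (1.1 equiv), THF, −40 → 0 °C; AcOH
Reagents that add atoms: none
Why: Base-mediated O→N acyl transfer (imide formation from an amide and an ester): the deprotonated C16 carboxamide attacks the C15 lactone carbonyl (5-exo-trig), the C12 alkoxide is expelled, and proton transfer to the acidic imide nitrogen drives the ring switch to the succinimide with the free 12-hydroxyl.

**Compound list**

1 | (+)-sclareolide | O=C1C[C@H]2[C@](C)(O1)CC[C@H]1C(C)(C)CCC[C@]21C | starting material
2 | 2α-chlorosclareolide | O=C1C[C@H]2[C@](C)(O1)CC[C@H]1C(C)(C)C[C@H](Cl)C[C@]21C | intermediate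
3 | 2α-chloro-8α-hydroxy-14,15,16-trinorlabdan-12-one | CC(=O)C[C@H]1[C@](C)(O)CC[C@H]2C(C)(C)C[C@H](Cl)C[C@]12C | intermediate
4 | 2α-chloro-8α-hydroxy-12,13,14,15,16-pentanorlabdan-11-yl acetate | CC(=O)OC[C@H]1[C@](C)(O)CC[C@H]2C(C)(C)C[C@H](Cl)C[C@]12C | intermediate
5 | 2α-chloro-12,13,14,15,16-pentanorlabd-7-en-11-yl acetate (9α-H) | CC(=O)OC[C@H]1C(C)=CC[C@H]2C(C)(C)C[C@H](Cl)C[C@]12C | intermediate
6 | 2α-chloro-6-oxo-12,13,14,15,16-pentanorlabd-7-en-11-yl acetate | CC(=O)OC[C@H]1C(C)=CC(=O)[C@H]2C(C)(C)C[C@H](Cl)C[C@]12C | intermediate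
7 | 2α-chloro-12,13,14,15,16-pentanorlabda-7,9(11)-dien-6-one | C=C1C(C)=CC(=O)[C@H]2C(C)(C)C[C@H](Cl)C[C@]12C | intermediate
8 | potassium 2α-chloro-12,13,14,15,16-pentanorlabda-6,8(17),9(11)-trien-6-olate | C=C1C(=C)C=C([O-])[C@H]2C(C)(C)C[C@H](Cl)C[C@]12C.[K+] | intermediate
9 | 2α-chloro-12,13,14,15,16-pentanorlabda-8(17),9(11)-dien-6-one | C=C1C(=C)CC(=O)[C@H]2C(C)(C)C[C@H](Cl)C[C@]12C | intermediate
10 | 2α-chloro-12,13,14,15,16-pentanorlabda-8(17),9(11)-dien-6β-ol | C=C1C(=C)C[C@@H](O)[C@H]2C(C)(C)C[C@H](Cl)C[C@]12C | intermediate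
11 | methyl 4-oxobutanoate | COC(=O)CCC=O | starting material
12 | methyl (3S)-3-formyl-4-hydroxybutanoate | O=C[C@H](CO)CC(=O)OC | intermediate
13 | (3S)-5-oxooxolane-3-carbaldehyde | O=C[C@@H]1COC(=O)C1 | intermediate
14 | 12-O-diethylboryl derivative of 15 | C=C1C[C@@H](O)[C@H]2C(C)(C)C[C@H](Cl)C[C@]2(C)[C@H]1C[C@H](OB(CC)CC)[C@@H]1COC(=O)C1 | intermediate
15 | (12S,13S)-2α-chloro-6β,12-dihydroxylabd-8(17)-en-15,16-olide | C=C1C[C@@H](O)[C@H]2C(C)(C)C[C@H](Cl)C[C@]2(C)[C@H]1C[C@H](O)[C@@H]1COC(=O)C1 | intermediate
16 | (12S,13S)-2α-chloro-6β,16-dihydroxylabd-8(17)-en-15,12-olide | C=C1C[C@@H](O)[C@H]2C(C)(C)C[C@H](Cl)C[C@]2(C)[C@H]1C[C@@H]1OC(=O)C[C@H]1CO | intermediate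
17 | (12S,13R)-2α-chloro-6β-hydroxy-15-oxo-12,15-epoxylabd-8(17)-en-16-oic acid | C=C1C[C@@H](O)[C@H]2C(C)(C)C[C@H](Cl)C[C@]2(C)[C@H]1C[C@@H]1OC(=O)C[C@H]1C(=O)O | intermediate
18 | (12S,13R)-2α-chloro-6β-hydroxy-15-oxo-12,15-epoxylabd-8(17)-en-16-amide | C=C1C[C@@H](O)[C@H]2C(C)(C)C[C@H](Cl)C[C@]2(C)[C@H]1C[C@@H]1OC(=O)C[C@H]1C(N)=O | intermediate
19 | haterumaimide F (2α-chloro, 6β-OH, 9α-H, 12S, 13R) | C=C1C[C@@H](O)[C@H]2C(C)(C)C[C@H](Cl)C[C@]2(C)[C@H]1C[C@H](O)[C@H]1CC(=O)NC1=O | target

**Count**

Total steps: 12. Longest linear sequence: 11 (steps 1–7 and 9–12).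

**Steps most likely to fail**

Step 9. The risks are C–C bond formation at the less hindered C17 terminus instead of C11, attack on the other aldehyde face, and β-elimination or epimerisation of the aldehyde before coupling. Fallback (C9 kept from sclareolide, C11 organochromium addition): it sets out from 5. Acetate methanolysis (K2CO3, MeOH) would give 2α-chlorodrimenol F1, and silylation (TBSCl, imidazole) its TBS ether F2. The allylic oxidation of step 5 would give the 7-en-6-one TBS ether F3. The deconjugation and reduction of step 7 would give the 6β-hydroxy-8(17)-ene TBS ether F4 (silanolate is a poor leaving group, so the vinylogous elimination should be slow). TBAF would give the 6β,11-diol F5, and I2/PPh3/imidazole at the primary hydroxyl the iodide F6. Takai alkylchromium addition of F6 to 13 (CrCl2, cat. CoPc, DMF) comes back to the route at 15, which is lactonised with CSA to 16 as in step 9. C12 would then be under Felkin control only, so the 12-epimer would have to be separated.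

Step 7. The risks are reconjugation of the β,γ-unsaturated ketone before hydride arrives and competing α′-deprotonation at C5. Fallback (slow release of the ketone under reducing conditions): it sets out from 7. Enol acetylation (Ac2O, TMSCl, NaI, or KHMDS then Ac2O) would give the isolable trienyl acetate F7. Treatment with NaBH4 in EtOH/THF (dienol acetate–borohydride deconjugative reduction, as used for Δ4-3-keto steroids) would unmask the C7-protonated ketone in the presence of excess hydride and come back at 10.

Step 4. The risk is poor regioselectivity of proton loss from the C8 cation (exocyclic and Δ8(9) alkenes). Fallback (kinetic elimination, then radical isomerisation): it sets out from 4. SOCl2/pyridine at −78 °C would give the kinetic exocyclic alkene, 2α-chloro-12,13,14,15,16-pentanorlabd-8(17)-en-11-yl acetate F8. Cobalt-salen/PhSiH3 hydrogen-atom-transfer isomerisation (1,1-disubstituted to trisubstituted alkene, via abstraction of the more accessible C7 hydrogen) would come back at 5.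

**Further compounds**

F1 | step 9 | 2α-chloro-12,13,14,15,16-pentanorlabd-7-en-11-ol (2α-chlorodrimenol) | OC[C@H]1C(C)=CC[C@H]2C(C)(C)C[C@H](Cl)C[C@]12C
F2 | step 9 | 11-O-TBS ether of F1 | CC(C)(C)[Si](C)(C)OC[C@H]1C(C)=CC[C@H]2C(C)(C)C[C@H](Cl)C[C@]12C
F3 | step 9 | 11-(tert-butyldimethylsilyloxy)-2α-chloro-12,13,14,15,16-pentanorlabd-7-en-6-one | CC(C)(C)[Si](C)(C)OC[C@H]1C(C)=CC(=O)[C@H]2C(C)(C)C[C@H](Cl)C[C@]12C
F4 | step 9 | 11-(tert-butyldimethylsilyloxy)-2α-chloro-12,13,14,15,16-pentanorlabd-8(17)-en-6β-ol | C=C1C[C@@H](O)[C@H]2C(C)(C)C[C@H](Cl)C[C@]2(C)[C@H]1CO[Si](C)(C)C(C)(C)C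
F5 | step 9 | 2α-chloro-12,13,14,15,16-pentanorlabd-8(17)-ene-6β,11-diol | C=C1C[C@@H](O)[C@H]2C(C)(C)C[C@H](Cl)C[C@]2(C)[C@H]1CO
F6 | step 9 | 2α-chloro-11-iodo-12,13,14,15,16-pentanorlabd-8(17)-en-6β-ol | C=C1C[C@@H](O)[C@H]2C(C)(C)C[C@H](Cl)C[C@]2(C)[C@H]1CI
F7 | step 7 | 2α-chloro-12,13,14,15,16-pentanorlabda-6,8(17),9(11)-trien-6-yl acetate | C=C1C(=C)C=C(OC(C)=O)[C@H]2C(C)(C)C[C@H](Cl)C[C@]12C
F8 | step 4 | 2α-chloro-12,13,14,15,16-pentanorlabd-8(17)-en-11-yl acetate | CC(=O)OC[C@H]1C(=C)CC[C@H]2C(C)(C)C[C@H](Cl)C[C@]12C
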